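**Retrosynthetic overview**

- The strategy rests on ring B: its oxygens at C2' (free OH) and C5' (OMe) are para to each other and flank the C1' attachment carbon. In chromene numbering this is C5–OH, C6–aryl, C8–OMe, a hydroquinone pattern that arises when a quinone accepts a carbon nucleophile.
- Key disconnection: C3–C1' and O1–C2 of ring C, formed together by conjugate addition of an ortho-hydroxyaryl enaminone (ring A) to 2,2-dimethyl-2H-chromene-5,8-dione (rings B and D) with chromone annulation.
- The enaminone comes from 2,4-dihydroxyacetophenone (4-O-MOM, then DMF dimethyl acetal). The quinone comes from 2,5-dimethoxyphenol and 3-chloro-3-methylbut-1-yne (propargyl ether, Claisen cascade closing ring D, oxidative demethylation).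
- Endgame: site-selective methylation of the exposed C8 hydroxyl, then MOM removal. Ring order: D, then C; rings A and B come from the starting materials.

Key step: step 6

Remark: ring B is numbered as the 2H-chromene throughout (chromene C5, C6, C8 = isoflavone C2', C1', C5'). The target is achiral, so no stereocentre has to be set.

**Route**

Step 1
Reactants: 1 2,4-dihydroxyacetophenone
Product: 2 1-[2-hydroxy-4-(methoxymethoxy)phenyl]ethan-1-one
Conditions: MOMCl (1.1 equiv), K2CO3, acetone, 0 °C to rt
Reagents that add atoms: chloromethyl methyl ether (MOMCl), COCCl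
Why: Williamson-type O-alkylation takes only the 4-hydroxyl, because the 2-hydroxyl is held in a hydrogen bond to the acetyl carbonyl and is far less nucleophilic.

Step 2
Reactants: 2 1-[2-hydroxy-4-(methoxymethoxy)phenyl]ethan-1-one
Product: 3 (E)-3-(dimethylamino)-1-[2-hydroxy-4-(methoxymethoxy)phenyl]prop-2-en-1-one
Conditions: DMF dimethyl acetal (2 equiv), toluene, 90 °C
Reagents that add atoms: N,N-dimethylformamide dimethyl acetal, COC(OC)N(C)C
Why: Condensation of the methyl ketone with the amide acetal (enaminone formation) should give the E-configured vinylogous amide with loss of methanol, the chelated phenol staying free and the MOM ether untouched.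

Step 3
Reactants: 4 2,5-dimethoxyphenol; 5 3-chloro-3-methylbut-1-yne
Product: 6 1,4-dimethoxy-2-[(2-methylbut-3-yn-2-yl)oxy]benzene
Conditions: K2CO3, KI (cat.), CuI (cat.), acetone, reflux
Reagents that add atoms: none
Why: Copper-assisted O-alkylation of the phenoxide by the tertiary propargylic chloride (propargyl etherification) is the standard entry to aryl 1,1-dimethylpropargyl ethers.

Step 4
Reactants: 6 1,4-dimethoxy-2-[(2-methylbut-3-yn-2-yl)oxy]benzene
Product: 9 5,8-dimethoxy-2,2-dimethyl-2H-chromene, via allenylphenol 7 (not isolated), via ortho-quinone methide 8 (not isolated)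
Conditions: PhNEt2, 190 °C
Reagents that add atoms: none
Why: Aromatic propargyl Claisen rearrangement to the only free ortho carbon gives allenylphenol 7, a 1,5-hydrogen shift gives quinone methide 8, and an oxa-6π electrocyclisation closes ring D.

Step 5
Reactants: 9 5,8-dimethoxy-2,2-dimethyl-2H-chromene
Product: 10 2,2-dimethyl-2H-chromene-5,8-dione
Conditions: (NH4)2Ce(NO3)6 (2.5 equiv), MeCN–H2O, 0 °C, short reaction time
Reagents that add atoms: water, O
Why: Oxidative demethylation of the para-dimethoxyarene by (NH4)2Ce(NO3)6 should proceed through the arene radical cation, which is attacked by water at the two methoxy-bearing carbons and releases two molecules of methanol to give the para-quinone.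

Step 6
Reactants: 3 (E)-3-(dimethylamino)-1-[2-hydroxy-4-(methoxymethoxy)phenyl]prop-2-en-1-one; 10 2,2-dimethyl-2H-chromene-5,8-dione
Product: 13 3-(5,8-dihydroxy-2,2-dimethyl-2H-chromen-6-yl)-7-(methoxymethoxy)chromen-4-one, via hydroquinone enaminone 11 (not isolated), via 2-(dimethylamino)chromanone aminal 12 (not isolated)
Conditions: 10 (1.3 equiv), MeCN, rt, Ar; then AcOH (2 equiv), rt; work-up: wash with aq. Na2S2O4
Reagents that add atoms: none
Why: Proposed new method: the α-carbon of enaminone 3 should add in Michael fashion to C6 of quinone 10 and the adduct should enolise to hydroquinone 11, drawn as the neutral α-aryl enaminone whose C-protonated form is the iminium ion. The chelated ortho phenol of the ketone ring then adds to the iminium carbon in a 6-exo-trig closure to aminal 12 and loss of dimethylamine gives the γ-pyrone, so that C3–C1' (chromene C6) and O1–C2 are formed and ring C is closed in one flask. The closest known reactions are the electrophile-triggered chromone annulation of ortho-hydroxyaryl enaminones, the Michael step of the Nenitzescu enamine–quinone condensation and the ring closure of α-aryl enaminones in the deoxybenzoin–DMF dimethyl acetal isoflavone synthesis; a quinone as the electrophile of this annulation is an extrapolation. No stereocentre is set, since the two centres of 12 disappear on elimination. The step needs regioselectivity on the quinone, which O1 should secure: it donates through C8a=C4a into the C5 carbonyl (a vinylogous ester), so the C8 carbonyl polarises C6=C7 and the nucleophile enters at C6, para to O1, as in 2-alkoxy-1,4-benzoquinones. It also needs the ketone-ring phenol and not the C5 hydroxyl of ring B to trap the iminium carbon (the latter would give the 3-aroylbenzofuran of the Nenitzescu pathway); the hydrogen-bonded, coplanar aryl ketone holds its phenol next to that carbon and in the first-formed adduct the C5 oxygen is still a carbonyl oxygen, which is why the addition is run without acid and AcOH is added only afterwards.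

Step 7
Reactants: 13 3-(5,8-dihydroxy-2,2-dimethyl-2H-chromen-6-yl)-7-(methoxymethoxy)chromen-4-one
Product: 14 3-(5-hydroxy-8-methoxy-2,2-dimethyl-2H-chromen-6-yl)-7-(methoxymethoxy)chromen-4-one
Conditions: MeI (1.05 equiv), K2CO3 (1.1 equiv), degassed acetone, rt, Ar
Reagents that add atoms: iodomethane, CI
Why: Williamson methylation with one equivalent of MeI should take the exposed C8 hydroxyl, because the C5 hydroxyl sits between the chromone and the peri C4–H of ring D and can hydrogen-bond to the chromone carbonyl.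

Step 8
Reactants: 14 3-(5-hydroxy-8-methoxy-2,2-dimethyl-2H-chromen-6-yl)-7-(methoxymethoxy)chromen-4-one
Product: 15 7-hydroxy-3-(5-hydroxy-8-methoxy-2,2-dimethyl-2H-chromen-6-yl)-4H-chromen-4-one
Conditions: HCl (cat., conc. aq.), MeOH, 40 °C
Reagents that add atoms: none
Why: Acid-catalysed acetal exchange in methanol (MOM cleavage) should free the 7-hydroxyl, while the 2,2-dimethylchromene, the chromone and the aryl methyl ether tolerate dilute acid at this temperature.

**Compound list**

1 | 2,4-dihydroxyacetophenone | CC(=O)c1ccc(O)cc1O | starting material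
2 | 1-[2-hydroxy-4-(methoxymethoxy)phenyl]ethan-1-one | CC(=O)c1ccc(OCOC)cc1O | intermediate
3 | (E)-3-(dimethylamino)-1-[2-hydroxy-4-(methoxymethoxy)phenyl]prop-2-en-1-one | CN(C)/C=C/C(=O)c1ccc(OCOC)cc1O | intermediate
4 | 2,5-dimethoxyphenol | COc1ccc(OC)c(O)c1 | starting material
5 | 3-chloro-3-methylbut-1-yne | CC(C)(Cl)C#C | starting material
6 | 1,4-dimethoxy-2-[(2-methylbut-3-yn-2-yl)oxy]benzene | COc1ccc(OC)c(OC(C)(C)C#C)c1 | intermediate
7 | 3,6-dimethoxy-2-(3-methylbuta-1,2-dien-1-yl)phenol (allenylphenol, formed in the flask) | COc1ccc(OC)c(O)c1C=C=C(C)C | intermediate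
8 | (6Z)-2,5-dimethoxy-6-(3-methylbut-2-en-1-ylidene)cyclohexa-2,4-dien-1-one (ortho-quinone methide, formed in the flask) | CC(C)=C/C=C1\C(=O)C(OC)=CC=C1OC | intermediate
9 | 5,8-dimethoxy-2,2-dimethyl-2H-chromene | COc1ccc(OC)c2c1OC(C)(C)C=C2 | intermediate
10 | 2,2-dimethyl-2H-chromene-5,8-dione | CC1(C)C=CC2=C(O1)C(=O)C=CC2=O | intermediate
11 | 2-(5,8-dihydroxy-2,2-dimethyl-2H-chromen-6-yl)-3-(dimethylamino)-1-[2-hydroxy-4-(methoxymethoxy)phenyl]prop-2-en-1-one (hydroquinone enaminone, formed in the flask, alkene geometry not defined) | CN(C)C=C(C(=O)c1ccc(OCOC)cc1O)c1cc(O)c2OC(C)(C)C=Cc2c1O | intermediate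
12 | 3-(5,8-dihydroxy-2,2-dimethyl-2H-chromen-6-yl)-2-(dimethylamino)-7-(methoxymethoxy)chroman-4-one (aminal, formed in the flask, racemic, relative configuration not defined) | COCOc1ccc2c(c1)OC(N(C)C)C(c1cc(O)c3OC(C)(C)C=Cc3c1O)C2=O | intermediate
13 | 3-(5,8-dihydroxy-2,2-dimethyl-2H-chromen-6-yl)-7-(methoxymethoxy)chromen-4-one | COCOc1ccc2c(c1)occ(-c1cc(O)c3OC(C)(C)C=Cc3c1O)c2=O | intermediate
14 | 3-(5-hydroxy-8-methoxy-2,2-dimethyl-2H-chromen-6-yl)-7-(methoxymethoxy)chromen-4-one | COCOc1ccc2c(c1)occ(-c1cc(OC)c3OC(C)(C)C=Cc3c1O)c2=O | intermediate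
15 | 7-hydroxy-3-(5-hydroxy-8-methoxy-2,2-dimethyl-2H-chromen-6-yl)-4H-chromen-4-one | COc1cc(-c2coc3cc(O)ccc3c2=O)c(O)c2c1OC(C)(C)C=C2 | target

**Step count**

Total: 8 steps. Longest linear sequence: 6 steps (steps 3 to 8, from 2,5-dimethoxyphenol).

**Steps most likely to fail**

1. Step 6 (key step, proposed method). Several processes could defeat it:
- trapping of the iminium carbon by the ring B C5 hydroxyl, which gives the benzofuran skeleton;
- slow conjugate addition to the electron-rich alkoxyquinone;
- redox exchange between product hydroquinone and quinone;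
- conjugate addition of liberated dimethylamine to the quinone.

The fallback is a Suzuki–Miyaura assembly of known steps; it sets out from 3, 4 and 5 and returns at 13. Enaminone 3 would be cyclised with I2 and pyridine in CHCl3 to 3-iodo-7-(methoxymethoxy)chromen-4-one F1. Phenol 4 would be brominated para to the hydroxyl (NBS, MeCN, 0 °C) to 4-bromo-2,5-dimethoxyphenol F2. This would be etherified with 5 under the conditions of step 3 to 1-bromo-2,5-dimethoxy-4-[(2-methylbut-3-yn-2-yl)oxy]benzene F3, and heated as in step 4 to 6-bromo-5,8-dimethoxy-2,2-dimethyl-2H-chromene F4. Miyaura borylation (B2pin2, PdCl2(dppf), KOAc, dioxane, 90 °C) would give 2-(5,8-dimethoxy-2,2-dimethyl-2H-chromen-6-yl)-4,4,5,5-tetramethyl-1,3,2-dioxaborolane F5. Coupling with F1 (Pd(PPh3)4, Na2CO3, DME–H2O, 80 °C) would give 3-(5,8-dimethoxy-2,2-dimethyl-2H-chromen-6-yl)-7-(methoxymethoxy)chromen-4-one F6. Oxidative demethylation with (NH4)2Ce(NO3)6 as in step 5 would give 6-[7-(methoxymethoxy)-4-oxo-4H-chromen-3-yl]-2,2-dimethyl-2H-chromene-5,8-dione F7, and reduction with aq. Na2S2O4 leads back to 13.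

2. Step 7. Methylation could occur at both hydroxyls or at the wrong one, and the hydroquinone could be oxidised by air under base. The fallback replaces selective methylation by sterically controlled silylation; it sets out from 13 and returns at 15. TIPSCl and imidazole in DMF at 0 °C should silylate only the exposed C8 hydroxyl and give 3-{5-hydroxy-2,2-dimethyl-8-[(triisopropylsilyl)oxy]-2H-chromen-6-yl}-7-(methoxymethoxy)chromen-4-one F8. MOMCl and iPr2NEt in CH2Cl2 would cap the hindered C5 hydroxyl as 7-(methoxymethoxy)-3-{5-(methoxymethoxy)-2,2-dimethyl-8-[(triisopropylsilyl)oxy]-2H-chromen-6-yl}chromen-4-one F9. Bu4NF in THF would free 3-[8-hydroxy-5-(methoxymethoxy)-2,2-dimethyl-2H-chromen-6-yl]-7-(methoxymethoxy)chromen-4-one F10. MeI and K2CO3, now with a single free hydroxyl, would give 3-[8-methoxy-5-(methoxymethoxy)-2,2-dimethyl-2H-chromen-6-yl]-7-(methoxymethoxy)chromen-4-one F11. The acid of step 8 then removes both acetals to give 15.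

3. Step 3. Loss of HCl from the tertiary propargylic chloride could outpace O-alkylation of the phenoxide, which carries an ortho methoxy group. The fallback is a direct chromene annulation; it sets out from 4 and returns at 9, replacing steps 3 and 4. Phenol 4 would be heated with 3-methylbut-2-enal and PhB(OH)2 in toluene with catalytic propionic acid under removal of water. This ortho-specific condensation passes through 5,8-dimethoxy-4-(2-methylprop-1-en-1-yl)-2-phenyl-4H-1,3,2-benzodioxaborinine F12, which fragments on heating to quinone methide 8 and closes to 9.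

Further compounds
F1 | step 6 | 3-iodo-7-(methoxymethoxy)chromen-4-one | COCOc1ccc2c(c1)occ(I)c2=O
F2 | step 6 | 4-bromo-2,5-dimethoxyphenol | COc1cc(Br)c(OC)cc1O
F3 | step 6 | 1-bromo-2,5-dimethoxy-4-[(2-methylbut-3-yn-2-yl)oxy]benzene | COc1cc(Br)c(OC)cc1OC(C)(C)C#C
F4 | step 6 | 6-bromo-5,8-dimethoxy-2,2-dimethyl-2H-chromene | COc1cc(Br)c(OC)c2c1OC(C)(C)C=C2
F5 | step 6 | 2-(5,8-dimethoxy-2,2-dimethyl-2H-chromen-6-yl)-4,4,5,5-tetramethyl-1,3,2-dioxaborolane | COc1cc(B2OC(C)(C)C(C)(C)O2)c(OC)c2c1OC(C)(C)C=C2
F6 | step 6 | 3-(5,8-dimethoxy-2,2-dimethyl-2H-chromen-6-yl)-7-(methoxymethoxy)chromen-4-one | COCOc1ccc2c(c1)occ(-c1cc(OC)c3OC(C)(C)C=Cc3c1OC)c2=O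
F7 | step 6 | 6-[7-(methoxymethoxy)-4-oxo-4H-chromen-3-yl]-2,2-dimethyl-2H-chromene-5,8-dione | COCOc1ccc2c(c1)occ(C1=CC(=O)C3=C(C=CC(C)(C)O3)C1=O)c2=O
F8 | step 7 | 3-{5-hydroxy-2,2-dimethyl-8-[(triisopropylsilyl)oxy]-2H-chromen-6-yl}-7-(methoxymethoxy)chromen-4-one | COCOc1ccc2c(c1)occ(-c1cc(O[Si](C(C)C)(C(C)C)C(C)C)c3OC(C)(C)C=Cc3c1O)c2=O
F9 | step 7 | 7-(methoxymethoxy)-3-{5-(methoxymethoxy)-2,2-dimethyl-8-[(triisopropylsilyl)oxy]-2H-chromen-6-yl}chromen-4-one | COCOc1ccc2c(c1)occ(-c1cc(O[Si](C(C)C)(C(C)C)C(C)C)c3OC(C)(C)C=Cc3c1OCOC)c2=O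
F10 | step 7 | 3-[8-hydroxy-5-(methoxymethoxy)-2,2-dimethyl-2H-chromen-6-yl]-7-(methoxymethoxy)chromen-4-one | COCOc1ccc2c(c1)occ(-c1cc(O)c3OC(C)(C)C=Cc3c1OCOC)c2=O
F11 | step 7 | 3-[8-methoxy-5-(methoxymethoxy)-2,2-dimethyl-2H-chromen-6-yl]-7-(methoxymethoxy)chromen-4-one | COCOc1ccc2c(c1)occ(-c1cc(OC)c3OC(C)(C)C=Cc3c1OCOC)c2=O
F12 | step 3 | 5,8-dimethoxy-4-(2-methylprop-1-en-1-yl)-2-phenyl-4H-1,3,2-benzodioxaborinine (racemic, formed in the flask) | COc1ccc(OC)c2c1OB(c1ccccc1)OC2C=C(C)C
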